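The coupling partner exceeds the solid substrate by just 1.00 mM, and what to watch in this flask is how much of the solid substrate charge stays out of target over that thin excess.

solid substrate 0.0050 M; coupling partner 6.00 mM; time 15 min

    starting material + coupling partner ⇌ intermediate A (K1 = 41 L mol⁻¹, k1 = 24 L mol⁻¹ s⁻¹)
    starting material ⇌ intermediate B (K2 = 1.3, k2 = 0.54 s⁻¹)
    coupling partner + intermediate B ⇌ target (K3 = 4200 L mol⁻¹, k3 = 5.8 L mol⁻¹ s⁻¹)
    solid substrate ⇌ starting material, rate k4*(cs4 - [starting material]) while solid is left; crystals form when [starting material] > cs4 (cs4 = 4.8 mM, k4 = 0.033 s⁻¹)

- solid, in amounts per volume of the solution: solid substrate
- at the start none of the solid substrate is in solution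
- what has only dissolved of solid substrate counts as not reacted
- what has gone from starting material into another species counts as reacted, even if it can come back
- run time (flask): 15 min

* part of the solid substrate that has turned into other species by 15 min (what has only dissolved does not count)
* how much target there is at 15 min, in percent of the solid substrate charged
* how much intermediate B there is at 15 min, in percent of the solid substrate charged

I go from the fastest clock to the slowest. Starting material and intermediate B relax into each other with a half-life of 0.726 s, quicker than the forward half-life of 4.81 s towards intermediate A, so I take what dissolves as split at once in the ratio 1.3. With the partner as charged, intermediate A can reach a quarter of starting material, and I drop it as small. Dissolving the charge takes 31.6 s at the full rate, and intermediate B, with the partner as charged, has a forward half-life of 19.9 s towards target; both are short against 15 min.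

Target is the large thing, so I reckon the small one. Let r be the part of the solid substrate charge standing as starting material plus intermediate B. Then target is the charge minus r, and the partner left is the excess plus r. At equilibrium, target divided by r times partner is 2370 L mol⁻¹. The positive root is 0.905 mM: this is the remainder, the part of the charge held out of target at equilibrium. The last approach to it has a half-life of 65.4 s, short against 15 min, so I commit to equilibrium: conversion 92.1 %, target 81.9 %, intermediate B 10.2 %.

The forecast gives 92.2 % converted, 81.4 % target and 10.2 % intermediate B, holding that “the system reaches full equilibrium”. Its target stands 0.50 percentage points below mine, and I dropped intermediate A.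

The flask gives 92.2 % converted, 81.4 % target and 10.2 % intermediate B, with starting material plus intermediate B at 18.0 % against a remainder of 18.1 % of the charge. The neighbouring flask with 0.0015 M of coupling partner has an excess of −3.50 mM, which is a shortfall; the same root gives a remainder of 3.66 mM, or 73.1 % of its solid substrate charge, leaving 26.9 % as target. That flask holds 26.7 % target, 41.3 % intermediate B and 31.8 % starting material.

The constants used here come from no measurement; no experiment stands behind them.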